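The pitfall in these runs is to read the rise of rate with charge as an effect of catalyst. Monday's, Tuesday's and Thursday's runs raise substrate and free catalyst together, at 2.5 mol%, with partner at 0.80 equiv and impurity at 0.015 M, so whatever is read from them holds along that line of charges.

all flasks: added ligand 0.89 mM
- Monday's: substrate 0.033 M; partner 0.80 equiv; protic impurity 0.015 M; free catalyst 2.5 mol%; run made earlier
- Tuesday's: substrate 0.085 M; partner 0.80 equiv; protic impurity 0.015 M; free catalyst 2.5 mol%; run made earlier
- Thursday's: substrate 0.15 M; partner 0.80 equiv; protic impurity 0.015 M; free catalyst 2.5 mol%; run made earlier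
- Saturday's: substrate 0.050 M; partner 0.95 equiv; protic impurity 0.015 M; free catalyst 2.5 mol%; run made earlier
- autumn: substrate 0.20 M; partner 1.60 equiv; protic impurity 0.0500 M; free catalyst 2.5 mol%; time 3.0 min
- summer: substrate 0.050 M; partner 0.800 equiv; protic impurity 0.0150 M; free catalyst 2.5 mol%; time 3.0 min
- midnight: substrate 0.050 M; partner 0.800 equiv; protic impurity 0.0150 M; free catalyst 10 mol%; time 3.0 min
- dusk: substrate 0.030 M; partner 0.800 equiv; protic impurity 0.0500 M; free catalyst 2.5 mol%; time 3.0 min

| run | time / s | target / % | substrate / % |
|---|---|---|---|
| Monday's | 10.0 | 2.0 | 97.9 |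
| Monday's | 15.0 | 1.9 | 97.5 |
| Monday's | 25.0 | 4.5 | 96.0 |
| Monday's | 50.0 | 8.7 | 89.9 |
| Monday's | 90.0 | 16.5 | 83.7 |
| Tuesday's | 10.0 | 3.5 | 96.6 |
| Tuesday's | 15.0 | 5.8 | 94.7 |
| Tuesday's | 25.0 | 10.0 | 90.0 |
| Tuesday's | 50.0 | 19.2 | 81.2 |
| Tuesday's | 90.0 | 31.5 | 68.7 |
| Thursday's | 10.0 | 6.9 | 94.5 |
| Thursday's | 15.0 | 8.3 | 91.4 |
| Thursday's | 25.0 | 13.4 | 86.7 |
| Thursday's | 50.0 | 25.3 | 74.7 |
| Thursday's | 90.0 | 42.0 | 58.6 |
| Saturday's | 10.0 | 2.2 | 97.1 |
| Saturday's | 15.0 | 4.1 | 96.7 |
| Saturday's | 25.0 | 7.5 | 93.3 |
| Saturday's | 50.0 | 13.4 | 86.8 |
| Saturday's | 90.0 | 23.2 | 77.0 |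

(standard deviation of a reading: 0.5 percentage points)

1. ranking by amount of target, in percent of the substrate charged, from high to low, at 3.0 min (autumn / summer / midnight / dusk)
2. the same order at 20 s (autumn / summer / midnight / dusk)
3. the amount of target, in percent of the substrate charged of the flask you put first, at 3.0 min
4. the amount of target, in percent of the substrate charged of the flask you put last, at 3.0 min

- no earlier run changes the charge of protic impurity; that part of a forecast is a guess

Target and substrate add up to 101% in Thursday's last reading, so substrate lost can stand for target made. In powers of ten, a flask is a decade count: the common logarithm of substrate charged over substrate left. Thursday's run reaches 0.232 decades by 90.0 s, Monday's 0.0773. The logarithm of that ratio over the logarithm of the substrate ratio gives 0.726, the decade slope: powers of ten of decade count gained per power of ten of charge along the line.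

Autumn shares the loading of the line but not the rest of it: its 0.20 M of substrate lies beyond the runs, and it charges 1.60 equiv of partner and 0.0500 M of impurity, so the slope reaches it only as an extrapolation across those differences. It runs twice as long as Thursday's last reading. With that reservation, my reckoning leaves 26.8% of its substrate, which is 0.572 decades and 73.2% target. Dusk, reckoned the same way from Monday's run, leaves 71.7%, so 28.3% target. Midnight holds the same catalyst concentration as autumn, 5.00 mM, but stands off the line, so the slope does not serve it.

The weak link is dusk, which charges 0.0500 M of impurity against 0.0240 M of partner, and no run moves the impurity. Monday's run is the nearest test, with 0.015 M of impurity against 0.0264 M of partner. Its decade count per time stands at 0.0555 /min by 50.0 s and 0.0515 /min by 90.0 s, with no clear bend beyond the scatter. So dusk keeps my figure, with the impurity lowering it by an unknown amount.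

The forecast differs there. It gives autumn > midnight > summer > dusk at 3.0 min, midnight > autumn > summer > dusk at 20 s, 72% for the first flask and 10% for the last, saying “It may quench partner, and in dusk it exceeds partner”.

The flasks rank autumn > midnight > summer > dusk at 3.0 min and midnight > autumn > summer > dusk at 20 s; autumn gives 77.8% and dusk 21.5%.

    partner + free catalyst → catalyst intermediate A (k = 23.0 /M/s)
    catalyst intermediate A ⇌ released group + catalyst intermediate B (K = 0.0320 M, k = 1.00 /s)
    catalyst intermediate B ⇌ catalyst intermediate C (K = 3.70, k = 1.70 /s)
    substrate + catalyst intermediate C → catalyst intermediate D (k = 5.10 /M/s)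
    catalyst intermediate D → free catalyst + target (k = 94.0 /s)
    partner + protic impurity → quenched reagent (k = 0.250 /M/s)
    free catalyst + added ligand ⇌ idle complex, settled at all times (K = 640 /M)
    released group → by-product carried off (k = 0.0160 /s)

Autumn's 22% of substrate left is 0.654 decades, more than the reckoned 0.572. A neighbour of autumn charged with 0.62 mol% of free catalyst moves catalyst with substrate held. From autumn's own count, the decade slope puts its substrate at 57.8%, but that flask holds 70% and gives 29.6% target. Between these two flasks the slope reads 1.05, steeper than the 0.726 of the line.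

The readings are simulated with constants of no real substance, noise included.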